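**Retrosynthetic overview** (chain numbered C-1 = lactone carbonyl to C-12 = terminal methyl)
1. C-8=C-9 (E): cross-metathesis of a vinyl lactone (C-1 to C-8) with (3S,4R)-pent-1-ene-3,4-diyl diacetate (C-9 to C-12).
2. C-6–C-7, the key bond: electrochemical, chromium-catalysed γ-methoxyallylation of (2S)-6-oxo-3,6-dihydro-2H-pyran-2-carbaldehyde with acrolein dimethyl acetal; C-6 and C-7 are set from C-5.
3. The aldehyde comes from 2-deoxy-D-ribose: Wittig olefination, photochemical E→Z isomerisation/lactonisation, periodate cleavage.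
4. The diacetate comes from methyl (R)-lactate: silylation, one-pot reduction/Felkin–Anh vinyl addition (C-10 set from C-11), desilylation/acetylation.
5. Ring order: the dihydropyranone is the only ring and is closed in step 2, before either C–C coupling.

Assumption: the target is taken exactly as the SMILES encodes it (5S,6S,7R,8E,10S,11R); 2-deoxy-D-ribose is drawn as its open-chain aldehyde.

**Step 1**
Reactants: 1 2-deoxy-D-ribose; 2 ethyl (triphenylphosphoranylidene)acetate
Product: 3 ethyl (2E,5S,6R)-5,6,7-trihydroxyhept-2-enoate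
Conditions: THF, PhCO2H (cat.), 65 °C
Reagents that add atoms: none
Why: Wittig olefination; the stabilised ylide traps the open-chain aldehyde form of the lactol and gives the E-enoate without touching the two bought stereocentres.

**Step 2**
Reactants: 3 ethyl (2E,5S,6R)-5,6,7-trihydroxyhept-2-enoate
Product: 5 (6S)-6-[(1R)-1,2-dihydroxyethyl]-5,6-dihydro-2H-pyran-2-one, via (Z)-triol ester 4 (not isolated)
Conditions: hν (254 nm, quartz), MeSO3H (2 mol %), MeCN (0.02 M), 20 °C
Reagents that add atoms: none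
Why: Photochemical E→Z isomerisation followed by acid-catalysed lactonisation; only the Z ester can reach the 5-hydroxy group, so six-ring closure drains the photostationary mixture, and the ring carbon (C-5 of the target) keeps its bought configuration.

**Step 3**
Reactants: 5 (6S)-6-[(1R)-1,2-dihydroxyethyl]-5,6-dihydro-2H-pyran-2-one
Product: 6 (2S)-6-oxo-3,6-dihydro-2H-pyran-2-carbaldehyde
Conditions: NaIO4 (1.3 equiv), CH2Cl2/H2O (pH 7), 0 °C → rt; used crude
Reagents that add atoms: none
Why: Periodate (Malaprade) glycol cleavage; the ring oxygen is acylated, so only the terminal 1,2-diol is cut, and at neutral pH the C-5 centre is not epimerised.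

**Step 4**
Reactants: 6 (2S)-6-oxo-3,6-dihydro-2H-pyran-2-carbaldehyde; 7 3,3-dimethoxyprop-1-ene (acrolein dimethyl acetal)
Product: 10 (6S)-6-[(1S,2R)-1-hydroxy-2-methoxybut-3-en-1-yl]-5,6-dihydro-2H-pyran-2-one, via 3-chloro-3-methoxyprop-1-ene 8 (not isolated), via trimethylsilyl ether 9 (not isolated)
Conditions: CrCl2 (15 mol %), Me3SiCl (2.5 equiv), 7 (3 equiv), Bu4NPF6 (0.1 M), THF/DMF 4:1, undivided cell, Al anode, Ni-foam cathode, constant current (2.5 F/mol), −20 °C; then citric acid, MeOH, 0 °C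
Reagents that add atoms: chlorotrimethylsilane, C[Si](C)(C)Cl (chlorine in 8, silyl group in 9; neither remains in 10)
Why: Proposed new method: a catalytic, electro-reductive version of the chromium-mediated γ-alkoxyallylation — Me3SiCl (helped by the AlCl3 grown at the anode) ionises acetal 7 to chloro ether 8, CrCl2 abstracts the chlorine to give the 1-methoxyallyl radical, a second divalent chromium traps it as the (E)-γ-methoxyallyl trivalent chromium reagent, which adds to 6 at its methoxy-bearing carbon through a chair Zimmerman–Traxler transition state (6,7-anti) on the Felkin–Anh/Cornforth face of the α-acyloxy aldehyde (5,6-anti), so the 5S,6S,7R triad comes from the single bought centre C-5; Me3SiCl silylates the chromium alkoxide and the cathode returns trivalent chromium to divalent chromium at a potential that leaves aldehyde, enoate and acetal untouched; the closest known reaction types are the stoichiometric CrCl2/Me3SiI alkoxyallylation of aldehydes with unsaturated acetals and electro-catalytic Nozaki–Hiyama–Kishi couplings turned over by chlorosilanes (expected d.r. about 5:1, minor isomers removed by chromatography).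

**Step 5**
Reactants: 11 methyl (R)-lactate
Product: 12 methyl (2R)-2-[(tert-butyldimethylsilyl)oxy]propanoate
Conditions: TBSCl, imidazole, DMF, 0 °C → rt
Reagents that add atoms: tert-butyl(chloro)dimethylsilane, CC(C)(C)[Si](C)(C)Cl
Why: Imidazole-promoted O-silylation; the bulky, non-chelating silyl ether prepares the Felkin–Anh control of the next step and the stereocentre is not touched.

**Step 6**
Reactants: 12 methyl (2R)-2-[(tert-butyldimethylsilyl)oxy]propanoate
Product: 14 (3S,4R)-4-[(tert-butyldimethylsilyl)oxy]pent-1-en-3-ol, via silyloxy aldehyde 13 (not isolated)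
Conditions: iBu2AlH (1.05 equiv), CH2Cl2, −78 °C; then CH2=CHMgBr (2 equiv, THF), −78 → 0 °C; KNaC4H4O6 (aq.)
Reagents that add atoms: vinylmagnesium bromide, C=C[Mg]Br
Why: One-pot partial ester reduction and Grignard addition; Felkin–Anh (non-chelation) attack on the α-silyloxy aldehyde gives the 3,4-anti alcohol (about 5:1, syn isomer removed by chromatography), so C-10 is set by the lactate-derived C-11.

**Step 7**
Reactants: 14 (3S,4R)-4-[(tert-butyldimethylsilyl)oxy]pent-1-en-3-ol
Product: 16 (3S,4R)-pent-1-ene-3,4-diyl diacetate, via pentenediol 15 (not isolated)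
Conditions: Bu4NF, THF, 0 °C; then Ac2O, pyridine, DMAP (cat.), 0 °C → rt
Reagents that add atoms: acetic anhydride, CC(=O)OC(C)=O
Why: Fluoride desilylation followed by DMAP-catalysed acetylation in one pot, because the volatile, water-soluble diol is best not isolated; no stereocentre is touched.

**Step 8**
Reactants: 10 (6S)-6-[(1S,2R)-1-hydroxy-2-methoxybut-3-en-1-yl]-5,6-dihydro-2H-pyran-2-one; 16 (3S,4R)-pent-1-ene-3,4-diyl diacetate
Product: 17 (6S)-6-[(1S,2R,3E,5S,6R)-5,6-diacetoxy-1-hydroxy-2-methoxyhept-3-en-1-yl]-5,6-dihydro-2H-pyran-2-one (CNP0375023.9)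
Conditions: second-generation Hoveyda–Grubbs catalyst, RuCl2(H2IMes)(=CH-C6H4-2-OiPr) (10 mol %), 16 (4 equiv), 1,4-benzoquinone (10 mol %), CH2Cl2, 40 °C
Reagents that add atoms: none
Why: Olefin cross-metathesis; both partners are allylic-oxygenated terminal alkenes (type 2) that dimerise slowly, the conjugated ring alkene is inert, excess 16 drives the coupling, and the disubstituted alkene forms E-selectively without touching any stereocentre.

**Compound list**
1 | 2-deoxy-D-ribose, (3S,4R)-3,4,5-trihydroxypentanal (open-chain form) | OC[C@@H](O)[C@@H](O)CC=O | starting material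
2 | ethyl (triphenylphosphoranylidene)acetate | CCOC(=O)C=P(c1ccccc1)(c1ccccc1)c1ccccc1 | starting material
3 | ethyl (2E,5S,6R)-5,6,7-trihydroxyhept-2-enoate | OC[C@@H](O)[C@@H](O)C/C=C/C(=O)OCC | intermediate
4 | ethyl (2Z,5S,6R)-5,6,7-trihydroxyhept-2-enoate (not isolated) | OC[C@@H](O)[C@@H](O)C/C=C\C(=O)OCC | intermediate
5 | (6S)-6-[(1R)-1,2-dihydroxyethyl]-5,6-dihydro-2H-pyran-2-one | OC[C@@H](O)[C@@H]1CC=CC(=O)O1 | intermediate
6 | (2S)-6-oxo-3,6-dihydro-2H-pyran-2-carbaldehyde | O=C[C@@H]1CC=CC(=O)O1 | intermediate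
7 | 3,3-dimethoxyprop-1-ene (acrolein dimethyl acetal) | C=CC(OC)OC | starting material
8 | 3-chloro-3-methoxyprop-1-ene (racemic, not isolated) | C=CC(Cl)OC | intermediate
9 | (6S)-6-[(1S,2R)-2-methoxy-1-[(trimethylsilyl)oxy]but-3-en-1-yl]-5,6-dihydro-2H-pyran-2-one (not isolated) | CO[C@H](C=C)[C@@H](O[Si](C)(C)C)[C@@H]1CC=CC(=O)O1 | intermediate
10 | (6S)-6-[(1S,2R)-1-hydroxy-2-methoxybut-3-en-1-yl]-5,6-dihydro-2H-pyran-2-one | CO[C@H](C=C)[C@@H](O)[C@@H]1CC=CC(=O)O1 | intermediate
11 | methyl (R)-lactate | C[C@@H](O)C(=O)OC | starting material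
12 | methyl (2R)-2-[(tert-butyldimethylsilyl)oxy]propanoate | C[C@@H](O[Si](C)(C)C(C)(C)C)C(=O)OC | intermediate
13 | (2R)-2-[(tert-butyldimethylsilyl)oxy]propanal (not isolated) | C[C@@H](O[Si](C)(C)C(C)(C)C)C=O | intermediate
14 | (3S,4R)-4-[(tert-butyldimethylsilyl)oxy]pent-1-en-3-ol | C=C[C@H](O)[C@@H](C)O[Si](C)(C)C(C)(C)C | intermediate
15 | (3S,4R)-pent-1-ene-3,4-diol (not isolated) | C=C[C@H](O)[C@@H](C)O | intermediate
16 | (3S,4R)-pent-1-ene-3,4-diyl diacetate | C=C[C@H](OC(C)=O)[C@@H](C)OC(C)=O | intermediate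
17 | (6S)-6-[(1S,2R,3E,5S,6R)-5,6-diacetoxy-1-hydroxy-2-methoxyhept-3-en-1-yl]-5,6-dihydro-2H-pyran-2-one | CO[C@H](/C=C/[C@H](OC(C)=O)[C@@H](C)OC(C)=O)[C@@H](O)[C@@H]1CC=CC(=O)O1 | target

**Step count**
Total steps: 8. Longest linear sequence: 5 (steps 1, 2, 3, 4, 8).

**Three steps most likely to fail**

Step 4 (the proposed new method). Risks are acetal exchange between 7 and aldehyde 6, poor chromium turnover, and only moderate facial selectivity. The fallback uses known chemistry, sets out from 6 and comes back at 10. 3-Methoxy-1-(trimethylsilyl)prop-1-yne is lithiated (tBuLi, THF, −78 °C) and transmetalated with Ti(OiPr)4. The resulting allenyltitanium adds to 6 anti-selectively through a cyclic SE2′ transition state on the same Felkin face, giving (6S)-6-[(1S,2R)-1-hydroxy-2-methoxy-4-(trimethylsilyl)but-3-yn-1-yl]-5,6-dihydro-2H-pyran-2-one F3. Bu4NF buffered with AcOH removes the alkynyl silyl group to give (6S)-6-[(1S,2R)-1-hydroxy-2-methoxybut-3-yn-1-yl]-5,6-dihydro-2H-pyran-2-one F4. Semi-hydrogenation (H2, Pd/CaCO3 poisoned with Pb(OAc)2, quinoline) gives 10.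

Step 8 (cross-metathesis of two allylic-oxygenated alkenes). Risks are slow coupling and isomerisation of the allylic ether. The fallback changes the union to a Nozaki–Hiyama–Kishi coupling across C-7/C-8; it sets out from 5 and 16, comes back at 17, and replaces steps 3, 4 and 8. It also keeps both stereocentres of 1, so only C-7 is newly set.
- 5 is bis-silylated (Et3SiCl, imidazole) to (6S)-6-[(1R)-1,2-bis(triethylsilyloxy)ethyl]-5,6-dihydro-2H-pyran-2-one F5.
- Swern oxidation [(COCl)2, DMSO, Et3N] cleaves and oxidises only the primary silyl ether, giving (2S)-2-[(2S)-6-oxo-3,6-dihydro-2H-pyran-2-yl]-2-(triethylsilyloxy)acetaldehyde F6.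
- Ozonolysis of 16 (O3, then PPh3) gives (2R,3R)-2,3-diacetoxybutanal F7, and Takai olefination (CHI3, CrCl2, THF) converts it into (1E,3S,4R)-1-iodopent-1-ene-3,4-diyl diacetate F8.
- F8 and F6 are joined with CrCl2 and catalytic NiCl2 in DMSO (Felkin–Anh, 6,7-anti) to give (6S)-6-[(1R,2R,3E,5S,6R)-5,6-diacetoxy-2-hydroxy-1-(triethylsilyloxy)hept-3-en-1-yl]-5,6-dihydro-2H-pyran-2-one F9.
- O-Methylation (Me3OBF4, 1,8-bis(dimethylamino)naphthalene, CH2Cl2) gives (6S)-6-[(1S,2R,3E,5S,6R)-5,6-diacetoxy-2-methoxy-1-(triethylsilyloxy)hept-3-en-1-yl]-5,6-dihydro-2H-pyran-2-one F10, and HF·pyridine then gives 17.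

Step 2 (photo-isomerisation/lactonisation of an unprotected triol). Risks are photodegradation of the lactone and incomplete drain of the E ester. The fallback makes the cis ester directly; it sets out from 1, comes back at 5, and replaces steps 1 and 2. 1 is treated with 2-methoxypropene and PPTS in DMF to give 2-deoxy-3,4-O-isopropylidene-D-erythro-pentopyranose F1. An Ando-type Z-selective Horner–Wadsworth–Emmons reaction of this lactol with ethyl (diphenoxyphosphoryl)acetate and NaH in THF gives ethyl (2Z)-4-[(4S,5R)-5-(hydroxymethyl)-2,2-dimethyl-1,3-dioxolan-4-yl]but-2-enoate F2. Aqueous CF3CO2H removes the acetonide and the freed 5-hydroxy group closes onto the cis ester to give 5.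

**Further compounds**
F1 | step 2 | 2-deoxy-3,4-O-isopropylidene-D-erythro-pentopyranose (anomeric mixture) | CC1(C)O[C@@H]2COC(O)C[C@@H]2O1
F2 | step 2 | ethyl (2Z)-4-[(4S,5R)-5-(hydroxymethyl)-2,2-dimethyl-1,3-dioxolan-4-yl]but-2-enoate | CCOC(=O)/C=C\C[C@@H]1OC(C)(C)O[C@@H]1CO
F3 | step 4 | (6S)-6-[(1S,2R)-1-hydroxy-2-methoxy-4-(trimethylsilyl)but-3-yn-1-yl]-5,6-dihydro-2H-pyran-2-one | CO[C@H](C#C[Si](C)(C)C)[C@@H](O)[C@@H]1CC=CC(=O)O1
F4 | step 4 | (6S)-6-[(1S,2R)-1-hydroxy-2-methoxybut-3-yn-1-yl]-5,6-dihydro-2H-pyran-2-one | CO[C@H](C#C)[C@@H](O)[C@@H]1CC=CC(=O)O1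
F5 | step 8 | (6S)-6-[(1R)-1,2-bis(triethylsilyloxy)ethyl]-5,6-dihydro-2H-pyran-2-one | CC[Si](CC)(CC)OC[C@@H](O[Si](CC)(CC)CC)[C@@H]1CC=CC(=O)O1
F6 | step 8 | (2S)-2-[(2S)-6-oxo-3,6-dihydro-2H-pyran-2-yl]-2-(triethylsilyloxy)acetaldehyde | O=C[C@@H](O[Si](CC)(CC)CC)[C@@H]1CC=CC(=O)O1
F7 | step 8 | (2R,3R)-2,3-diacetoxybutanal | O=C[C@H](OC(C)=O)[C@@H](C)OC(C)=O
F8 | step 8 | (1E,3S,4R)-1-iodopent-1-ene-3,4-diyl diacetate | I/C=C/[C@H](OC(C)=O)[C@@H](C)OC(C)=O
F9 | step 8 | (6S)-6-[(1R,2R,3E,5S,6R)-5,6-diacetoxy-2-hydroxy-1-(triethylsilyloxy)hept-3-en-1-yl]-5,6-dihydro-2H-pyran-2-one | O[C@H](/C=C/[C@H](OC(C)=O)[C@@H](C)OC(C)=O)[C@@H](O[Si](CC)(CC)CC)[C@@H]1CC=CC(=O)O1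
F10 | step 8 | (6S)-6-[(1S,2R,3E,5S,6R)-5,6-diacetoxy-2-methoxy-1-(triethylsilyloxy)hept-3-en-1-yl]-5,6-dihydro-2H-pyran-2-one | CO[C@H](/C=C/[C@H](OC(C)=O)[C@@H](C)OC(C)=O)[C@@H](O[Si](CC)(CC)CC)[C@@H]1CC=CC(=O)O1
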